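**Plan**

- Gentiside J is the docosyl ester of 2,3-dihydroxybenzoic acid: one benzene ring, substituents at C1 (ester), C2 and C3 (hydroxyls), an unbranched C22 chain, and no stereocentre.
- The retrosynthesis first masks the two phenols as methoxymethyl acetals. It then cuts both bonds at the ester carbonyl carbon together, the arene C1–C(=O) bond and the C(=O)–O(docosyl) bond, to give an aryl iodide, carbon monoxide and 1-docosanol. The C–I bond is traced back to a C–H bond ortho to an acetal oxygen of protected catechol.
- The feature that allows this is that the carbonyl carbon is a single carbon sitting between ring carbon C1 and the alkoxy oxygen of the chain, which is the unit that carbon monoxide supplies in an alkoxycarbonylation.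
- Forward order: catechol is protected, lithiated ortho to an acetal oxygen and iodinated; the chain and the carbonyl carbon are joined to the ring in one palladium-catalysed step; acid then releases the catechol.
- No ring is formed and no stereochemistry has to be set; only the 1,2,3-substitution pattern is controlled, by the directed lithiation.

Key step: step 3

Remark on the chemistry: HCl in step 4 is taken as anhydrous and catalytic, so each methoxymethyl carbon is assumed to leave as the mixed formal with isopropanol.

**Step 1**
Reactants: 1 catechol (benzene-1,2-diol)
Product: 3 1,2-bis(methoxymethoxy)benzene, via disodium catecholate 2 (not isolated)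
Conditions: NaH (2.4 equiv), DMF, 0 °C, argon; then MOMCl (2.4 equiv), 0 °C → rt
Reagents that add atoms: chloromethyl methyl ether (MOMCl), COCCl
Why: Williamson-type double O-alkylation of the catechol dianion by the highly electrophilic alpha-chloro ether should give the bis-acetal, which masks both phenols and supplies the directing groups for the next step.

**Step 2**
Reactants: 3 1,2-bis(methoxymethoxy)benzene
Product: 5 1-iodo-2,3-bis(methoxymethoxy)benzene, via aryllithium 4 (not isolated)
Conditions: n-BuLi (1.1 equiv), TMEDA, THF, 0 °C; then I2, THF, −78 °C → rt; aq. Na2S2O3 work-up
Reagents that add atoms: iodine, II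
Why: Directed ortho-metalation, in which the acetal oxygens coordinate butyllithium and deliver it to the adjacent ring C–H (C3 and C6 are equivalent by symmetry), followed by electrophilic iodination of the aryllithium, should place the iodine next to the two protected oxygens.

**Step 3**
Reactants: 5 1-iodo-2,3-bis(methoxymethoxy)benzene (1.2 equiv); 6 carbon monoxide; 7 1-docosanol
Product: 8 docosyl 2,3-bis(methoxymethoxy)benzoate
Conditions: Pd(OAc)2 (3 mol %), Xantphos (4 mol %), Et3N (3 equiv), CO (1 atm, balloon), 4 Å molecular sieves, toluene, 80 °C
Reagents that add atoms: none
Why: Zerovalent palladium, formed in the flask from Pd(OAc)2 and Xantphos, adds oxidatively to the C–I bond of 5, carbon monoxide coordinates and inserts by 1,1-migration of the aryl group to give an aroyl complex of divalent palladium, and Et3N-assisted attack of the primary hydroxyl of 7 on this acyl centre releases ester 8 and returns zerovalent palladium, so the C1–C(=O) and C(=O)–O bonds are both made in one operation. The closest known reaction type is the Heck-type palladium-catalysed alkoxycarbonylation of aryl halides under atmospheric carbon monoxide with a wide-bite-angle bisphosphine. No ring is closed and no stereocentre is created. Site selectivity rests on the single carbon–iodine bond, which is far more reactive toward zerovalent palladium than any C–H or C–O bond of the arene, and the ortho acetal oxygen is only a weak, hemilabile donor that should not block carbon monoxide insertion. Selectivity for the ester over the alpha-keto ester is secured by working at 1 atm and 80 °C, where a second insertion is slow, and dry conditions leave docosanol as the only nucleophile so that no benzoic acid forms. The methoxymethyl acetals are inert to the amine base and the neutral catalyst, and the iodide is used in slight excess so that the waxy alcohol, the component hardest to separate from the product, is consumed.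

**Step 4**
Reactants: 8 docosyl 2,3-bis(methoxymethoxy)benzoate
Product: 9 Gentiside J (docosyl 2,3-dihydroxybenzoate)
Conditions: HCl (4 M in 1,4-dioxane, cat.), i-PrOH/THF (1:1), 40 °C, argon; pH 6 phosphate buffer work-up
Reagents that add atoms: none
Why: Acid-catalysed acetal exchange (transacetalisation), in which protonation at the aryl acetal oxygen expels the phenol and the methoxymethyl cation is captured by isopropanol, should free both hydroxyls, while the hindered secondary alcohol is too poor a nucleophile to transesterify the docosyl ester under these mild conditions.

**Compound list**

1 | catechol (benzene-1,2-diol) | Oc1ccccc1O | starting material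
2 | disodium catecholate (disodium benzene-1,2-diolate) | [Na+].[Na+].[O-]c1ccccc1[O-] | intermediate
3 | 1,2-bis(methoxymethoxy)benzene | COCOc1ccccc1OCOC | intermediate
4 | [2,3-bis(methoxymethoxy)phenyl]lithium | [Li]c1cccc(OCOC)c1OCOC | intermediate
5 | 1-iodo-2,3-bis(methoxymethoxy)benzene | COCOc1cccc(I)c1OCOC | intermediate
6 | carbon monoxide | [C-]#[O+] | starting material
7 | 1-docosanol | CCCCCCCCCCCCCCCCCCCCCCO | starting material
8 | docosyl 2,3-bis(methoxymethoxy)benzoate | CCCCCCCCCCCCCCCCCCCCCCOC(=O)c1cccc(OCOC)c1OCOC | intermediate
9 | Gentiside J (docosyl 2,3-dihydroxybenzoate) | CCCCCCCCCCCCCCCCCCCCCCOC(=O)c1cccc(O)c1O | target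

**Step count**

Total steps: 4. Longest linear sequence: 4 steps (1 → 3 → 5 → 8 → 9).

**Steps most likely to fail, with fallbacks**

1. Step 3 (alkoxycarbonylation). The catalyst may aggregate to inactive palladium metal under carbon monoxide before the acyl complex is captured by a stoichiometric, sparingly soluble alcohol. Proto-deiodination or hydroxycarbonylation by traces of water could then take over.
 Fallback, setting out from 5 and returning at 8: the carbonyl carbon is first installed as an activated aryl ester without gaseous carbon monoxide, and the alcohol is brought in afterwards. Iodide 5 is treated with 2,4,6-trichlorophenyl formate, Pd(OAc)2, Xantphos and Et3N in toluene (rt to 60 °C); the formate releases carbon monoxide and the phenol in the flask. This aryloxycarbonylation should give 2,4,6-trichlorophenyl 2,3-bis(methoxymethoxy)benzoate F1. Acyl transfer from F1 to 1-docosanol 7 (Et3N, catalytic DMAP, THF, 45 °C) should then give 8.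

2. Step 2 (lithiation and iodination). Under- or over-metalation, and lithium–iodine exchange between aryllithium 4 and freshly formed iodide during the quench, may leave a mixture of non-iodinated, mono-iodinated and di-iodinated ethers. All are non-polar and hard to separate.
 Fallback, setting out from 3 (through its lithio derivative 4) and returning at 8: the aryllithium is quenched with CO2 (THF, −78 °C → rt) and the mixture is acidified cold with dilute HCl to pH 3–4. This should give 2,3-bis(methoxymethoxy)benzoic acid F2, which is separated from neutral material by extraction into aqueous NaHCO3. Steglich esterification of F2 with 1-docosanol 7 (DCC, catalytic DMAP, CH2Cl2, rt) should give 8. The carbonyl carbon then comes from carbon dioxide, and the iodide and the palladium step are bypassed.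

3. Step 4 (acetal removal). Acid-mediated exchange or loss of the docosyl ester may compete, or the released formaldehyde equivalent may recombine with the electron-rich catechol (ring hydroxymethylation, methylene bridging) before both acetals are gone.
 Fallback, setting out from 5 and returning at 9: the protecting groups are changed to benzyl ethers, which leave under neutral hydrogenolysis. Iodide 5 is deprotected while no ester is present (HCl, MeOH, rt) to 3-iodobenzene-1,2-diol F3. This is benzylated (benzyl bromide, K2CO3, DMF, rt) to 1,2-bis(benzyloxy)-3-iodobenzene F4. The same alkoxycarbonylation with 6 and 7 (Pd(OAc)2, Xantphos, Et3N, toluene, 80 °C) should give docosyl 2,3-bis(benzyloxy)benzoate F5. Hydrogenolysis (H2, 1 atm, Pd/C, EtOAc/THF, rt) should then release 9.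

**Further compounds**

F1 | step 3 | 2,4,6-trichlorophenyl 2,3-bis(methoxymethoxy)benzoate | COCOc1cccc(C(=O)Oc2c(Cl)cc(Cl)cc2Cl)c1OCOC
F2 | step 2 | 2,3-bis(methoxymethoxy)benzoic acid | COCOc1cccc(C(=O)O)c1OCOC
F3 | step 4 | 3-iodobenzene-1,2-diol | Oc1cccc(I)c1O
F4 | step 4 | 1,2-bis(benzyloxy)-3-iodobenzene | Ic1cccc(OCc2ccccc2)c1OCc1ccccc1
F5 | step 4 | docosyl 2,3-bis(benzyloxy)benzoate | CCCCCCCCCCCCCCCCCCCCCCOC(=O)c1cccc(OCc2ccccc2)c1OCc1ccccc1
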